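**Retrosynthetic overview**
- Target ⇐ PMB removal, ring-closing metathesis of an acrylate (butenolide, last ring), C4 ketone methylenation, and acetonide migration 6,7 → 7,8 to tell the 6-acetate from the 7-isobutyrate.
- C11 carbinol and side chain ⇐ chelation-controlled addition of a 2-(acryloyloxymethyl)allylstannane to a C11 aldehyde.
- Decalin ⇐ one-flask hydrogen-atom-transfer radical bicyclisation of an acyclic alkene/enoate/alkyne: ring A first (C5–C10, 6-exo-trig), ring B second (C9–C8, 6-exo-dig), then hydration of the exocyclic C8 alkene in the same flask.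
- Acyclic precursor ⇐ Nozaki–Hiyama–Kishi union (C4–C5) of an enoate aldehyde (C1 from Brown allylation of acrolein) with a vinyl triflate–alkyne (C6, C7 from L-tartrate).

Assumption: clerodane numbering is used for all intermediates (C1–C10 decalin, C11–C16 side chain, C17 on C8, C18 on C4, C19 on C5, C20 on C9); the C4 carbinol in 14–18 is an inconsequential epimer mixture that is oxidised in step 12.

**Step 1**
Reactants: 1 dimethyl (4R,5R)-2,2-dimethyl-1,3-dioxolane-4,5-dicarboxylate
Product: 3 (4R,5R)-4,5-diacetyl-2,2-dimethyl-1,3-dioxolane, via bis-Weinreb amide 2 (not isolated)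
Conditions: MeNH(OMe)·HCl (2.5 equiv), MeMgBr (9 equiv), THF, −20 → 0 °C; aq. NH4Cl
Reagents that add atoms: methylmagnesium bromide, C[Mg]Br; N,O-dimethylhydroxylamine hydrochloride, CNOC.Cl (kept in 2 only)
Why: One-pot Weinreb amidation/Grignard addition stops at the methyl ketone through the chelated tetrahedral intermediate, and the two tartrate stereocentres are not touched.

**Step 2**
Reactants: 3 (4R,5R)-4,5-diacetyl-2,2-dimethyl-1,3-dioxolane
Product: 4 [(4R,5R)-2,2-dimethyl-1,3-dioxolane-4,5-diyl]di(ethene-1,1-diyl) bis(trifluoromethanesulfonate)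
Conditions: KN(SiMe3)2 (2.3 equiv), PhNTf2 (2.3 equiv), THF, −78 °C
Reagents that add atoms: N-phenylbis(trifluoromethanesulfonimide), FC(F)(F)S(=O)(=O)N(c1ccccc1)S(=O)(=O)C(F)(F)F
Why: Kinetic enolisation on the methyl side of both ketones and O-triflation (enol triflate formation) keeps the C2 symmetry and the stereocentres.

**Step 3**
Reactants: 4 bis(enol triflate)
Product: 5 1-[(4R,5S)-5-ethynyl-2,2-dimethyl-1,3-dioxolan-4-yl]ethenyl trifluoromethanesulfonate
Conditions: LiN(iPr)2 (2.0 equiv), THF, −78 → −40 °C; aq. NH4Cl (4 and the diyne are separated, 4 is recycled)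
Reagents that add atoms: none
Why: Base-induced elimination of one enol triflate gives the terminal alkyne; the substrate is C2-symmetric, so the statistical mono-elimination can give only one mono-product.

**Step 4**
Reactants: 6 acrolein
Product: 7 (3S)-hexa-1,5-dien-3-ol
Conditions: (−)-Ipc2B(allyl), Et2O, −78 °C; then ethanolamine
Reagents that add atoms: (−)-B-allyldiisopinocampheylborane, C=CCB([C@@H]1C[C@@H]2C[C@H]([C@H]1C)C2(C)C)[C@@H]1C[C@@H]2C[C@H]([C@H]1C)C2(C)C
Why: Brown allylation through a chair Zimmerman–Traxler transition state delivers the allyl group to the Si face of the aldehyde and sets C1 as S.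

**Step 5**
Reactants: 7 (3S)-hexa-1,5-dien-3-ol
Product: 8 1-({[(3S)-hexa-1,5-dien-3-yl]oxy}methyl)-4-methoxybenzene
Conditions: NaH, 4-methoxybenzyl chloride, Bu4NI (cat.), THF/DMF, 0 → 23 °C
Reagents that add atoms: 4-methoxybenzyl chloride, COc1ccc(CCl)cc1
Why: Williamson etherification protects C1–OH without touching the stereocentre.

**Step 6**
Reactants: 8 PMB ether of (3S)-hexa-1,5-dien-3-ol
Product: 10 (4S)-4-[(4-methoxybenzyl)oxy]hex-5-en-1-ol, via alkylborane 9 (not isolated)
Conditions: 9-BBN (1.05 equiv), THF, 0 → 23 °C; then NaOH, H2O2, 0 °C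
Reagents that add atoms: hydrogen peroxide, OO; 9-borabicyclo[3.3.1]nonane, [H]B1C2CCCC1CCC2 (kept in 9 only)
Why: Anti-Markovnikov hydroboration–oxidation with the bulky borane is selective for the unhindered allyl alkene over the vinyl group next to the PMB ether.

**Step 7**
Reactants: 10 (4S)-4-[(4-methoxybenzyl)oxy]hex-5-en-1-ol; 11 methyl methacrylate
Product: 12 methyl (2E,4S)-7-hydroxy-4-[(4-methoxybenzyl)oxy]-2-methylhept-2-enoate
Conditions: second-generation Hoveyda–Grubbs catalyst (5 mol %), 11 (10 equiv), CH2Cl2, 40 °C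
Reagents that add atoms: none
Why: Olefin cross-metathesis of the only remaining terminal alkene with the 1,1-disubstituted acrylate gives the thermodynamically favoured E trisubstituted enoate.

**Step 8**
Reactants: 12 hydroxy enoate
Product: 13 methyl (2E,4S)-4-[(4-methoxybenzyl)oxy]-2-methyl-7-oxohept-2-enoate
Conditions: Dess–Martin periodinane, pyridine, CH2Cl2, 0 → 23 °C
Reagents that add atoms: none
Why: Dess–Martin oxidation of the primary alcohol to the aldehyde is neutral and does not touch the enoate or the C1 centre.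

**Step 9**
Reactants: 13 enoate aldehyde; 5 vinyl triflate–alkyne
Product: 14 methyl (2E,4S)-8-[(4S,5S)-5-ethynyl-2,2-dimethyl-1,3-dioxolan-4-yl]-7-hydroxy-4-[(4-methoxybenzyl)oxy]-2-methylnona-2,8-dienoate (both C4 epimers in clerodane numbering)
Conditions: CrCl2 (6 equiv), NiCl2 (2 mol %), DMF, 23 °C
Reagents that add atoms: none
Why: Nozaki–Hiyama–Kishi coupling adds the alkenylchromium species from the triflate to the aldehyde only (ester, enoate and alkyne are tolerated); the new C4 carbinol is formed unselectively and is erased in step 12.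

**Step 10**
Reactants: 14 acyclic alkene/enoate/alkyne
Product: 17 methyl 4,8-dihydroxy-1-[(4-methoxybenzyl)oxy]-6,7-(isopropylidenedioxy)-5,8,9-trimethyl-trans-decalin-9-carboxylate (C4 epimers; other centres as in the target), via exocyclic alkene 15 (not isolated), via hydroperoxide 16 (not isolated)
Conditions: Mn(dpm)3 (0.3 equiv; dpm = 2,2,6,6-tetramethylheptane-3,5-dionate), PhSiH3 (3 equiv), t-BuOOH (1.5 equiv), i-PrOH, Ar, 23 °C; then O2 (1 atm), PhSiH3 (2 equiv), 0 → 23 °C; then PPh3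
Reagents that add atoms: dioxygen, O=O
Why: Proposed new method: the manganese hydride transfers H• to the 1,1-disubstituted alkene, and the tertiary C5 radical closes ring A by 6-exo-trig addition to the enoate through a chair (C1–OPMB and the enoate arm equatorial, C19 axial, so C5/C10 come out trans). The α-ester C9 radical, with C10–H held in its plane by A(1,3) strain, then closes ring B by 6-exo-dig attack on the alkyne from the C5 side (C20 axial, C11 equatorial), and the vinyl radical is reduced to alkene 15. Under O2 the same catalyst hydrates 15, with O2 trapping the C8 radical anti to the axial C20 methyl (axial 8-OH, equatorial C17). Closest known chemistry: Shenvi-type hydrogen-atom-transfer radical cyclisations, Snider-type alkyne-terminated radical bicyclisations and the Mukaiyama hydration.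

**Step 11**
Reactants: 17 bicyclic ester
Product: 18 9-(hydroxymethyl) triol (4,8,11-triol; C4 epimers)
Conditions: LiAlH4, THF, 0 → 40 °C; Fieser work-up
Reagents that add atoms: none
Why: Hydride reduction of the hindered ester to the primary alcohol; acetonide, PMB ether and the stereocentres are inert.

**Step 12**
Reactants: 18 triol
Product: 19 8-hydroxy-1-[(4-methoxybenzyl)oxy]-6,7-(isopropylidenedioxy)-5,8,9-trimethyl-4-oxo-trans-decalin-9-carbaldehyde
Conditions: Dess–Martin periodinane (3 equiv), pyridine, CH2Cl2, 0 → 23 °C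
Reagents that add atoms: none
Why: Dess–Martin oxidation converts the secondary C4 alcohol (both epimers converge) and the primary C11 alcohol in one operation and leaves the tertiary C8 alcohol.

**Step 13**
Reactants: 20 2-methylprop-2-en-1-ol
Product: 21 2-[(tributylstannyl)methyl]prop-2-en-1-ol
Conditions: n-BuLi (2.2 equiv), TMEDA, Et2O, 0 → 23 °C; Bu3SnCl, −78 → 0 °C
Reagents that add atoms: tributyltin chloride, CCCC[Sn](Cl)(CCCC)CCCC
Why: Allylic deprotonation of the lithium alkoxide gives the O,C-dianion, which is stannylated at carbon.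

**Step 14**
Reactants: 21 2-[(tributylstannyl)methyl]prop-2-en-1-ol
Product: 22 2-[(tributylstannyl)methyl]prop-2-en-1-yl prop-2-enoate
Conditions: acryloyl chloride, Et3N, CH2Cl2, 0 °C
Reagents that add atoms: acryloyl chloride, C=CC(Cl)=O
Why: Simple O-acylation of the primary allylic alcohol.

**Step 15**
Reactants: 19 keto aldehyde; 22 allylstannane acrylate
Product: 24 11-O-isobutyrate of the (11R)-homoallylic alcohol [C11: CH(OCOiPr)CH2C(=CH2)CH2OC(O)CH=CH2], via homoallylic alcohol 23 (not isolated)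
Conditions: 22 (2 equiv), MgBr2·OEt2 (3 equiv), CH2Cl2, −40 → 0 °C; then i-PrCOCl, pyridine, DMAP (cat.), 0 → 23 °C
Reagents that add atoms: isobutyryl chloride, CC(C)C(Cl)=O
Why: Keck-type chelation-controlled allylstannane addition (SE2′): MgBr2 ties the aldehyde oxygen to the C8 hydroxyl, the formyl H sits in the crowded position next to C1–OPMB and the nucleophile attacks anti to C10, giving 11R; the magnesium alkoxide is acylated in the same flask and the C4 ketone and tertiary C8–OH do not react.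

**Step 16**
Reactants: 24 11-O-isobutyrate (6,7-acetonide)
Product: 26 6-O-acetyl-7,8-O-isopropylidene compound, via C6 alcohol 25 (not isolated)
Conditions: CSA (10 mol %), CH2Cl2, 23 °C; then pyridine, Ac2O, DMAP (cat.), 23 °C
Reagents that add atoms: acetic anhydride, CC(=O)OC(C)=O
Why: Acid-catalysed acetonide migration from the strained trans-diequatorial 6,7-diol to the cis 7,8-diol is thermodynamically driven and frees only C6–OH, which is then acetylated.

**Step 17**
Reactants: 26 6-acetate 7,8-acetonide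
Product: 27 6-O-acetyl-7,8-diol
Conditions: AcOH/H2O/THF (3:1:1), 45 °C
Reagents that add atoms: none
Why: Mild acetal hydrolysis removes the acetonide while the esters and the PMB ether survive.

**Step 18**
Reactants: 27 7,8-diol
Product: 28 7-O-isobutyrate (6-OAc, 7-OiBu, 8-OH, 11-OiBu; C4 ketone)
Conditions: i-PrCOCl, pyridine, DMAP (cat.), CH2Cl2, 0 °C
Reagents that add atoms: isobutyryl chloride, CC(C)C(Cl)=O
Why: Acylation is selective for the secondary C7 alcohol over the tertiary C8 alcohol.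

**Step 19**
Reactants: 28 C4 ketone
Product: 29 4(18)-methylidene compound
Conditions: Zn, CH2Br2, TiCl4, THF/CH2Cl2, 0 → 23 °C
Reagents that add atoms: dibromomethane, BrCBr
Why: Takai–Lombardo methylenation is non-basic, works on hindered ketones next to a quaternary carbon and leaves esters and the acrylate alone.

**Step 20**
Reactants: 29 acrylate diene
Product: 30 1-O-(4-methoxybenzyl) ether of the target
Conditions: second-generation Grubbs catalyst (10 mol %), toluene, 80 °C
Reagents that add atoms: none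
Why: Ring-closing metathesis between the acrylate and the side-chain 1,1-disubstituted alkene forms the β-substituted butenolide; the hindered exocyclic C4 methylene does not take part.

**Step 21**
Reactants: 30 PMB ether
Product: 31 target, (1S,5S,6S,7R,8S,9R,10R,11R)-6-acetoxy-1,8-dihydroxy-7,11-bis(2-methylpropanoyloxy)cleroda-4(18),13-dien-15,16-olide
Conditions: DDQ, CH2Cl2/pH 7 buffer (10:1), 0 → 23 °C
Reagents that add atoms: none
Why: Oxidative cleavage of the PMB ether frees C1–OH under neutral conditions that spare the esters, the butenolide and the exocyclic alkene.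

**Compound list**
1 | dimethyl (4R,5R)-2,2-dimethyl-1,3-dioxolane-4,5-dicarboxylate | COC(=O)[C@@H]1OC(C)(C)O[C@H]1C(=O)OC | starting material
2 | (4R,5R)-N4,N5-dimethoxy-N4,N5,2,2-tetramethyl-1,3-dioxolane-4,5-dicarboxamide | CON(C)C(=O)[C@@H]1OC(C)(C)O[C@H]1C(=O)N(C)OC | intermediate
3 | (4R,5R)-4,5-diacetyl-2,2-dimethyl-1,3-dioxolane | CC(=O)[C@@H]1OC(C)(C)O[C@H]1C(C)=O | intermediate
4 | [(4R,5R)-2,2-dimethyl-1,3-dioxolane-4,5-diyl]di(ethene-1,1-diyl) bis(trifluoromethanesulfonate) | C=C(OS(=O)(=O)C(F)(F)F)[C@@H]1OC(C)(C)O[C@H]1C(=C)OS(=O)(=O)C(F)(F)F | intermediate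
5 | 1-[(4R,5S)-5-ethynyl-2,2-dimethyl-1,3-dioxolan-4-yl]ethenyl trifluoromethanesulfonate | C#C[C@@H]1OC(C)(C)O[C@H]1C(=C)OS(=O)(=O)C(F)(F)F | intermediate
6 | acrolein | C=CC=O | starting material
7 | (3S)-hexa-1,5-dien-3-ol | C=CC[C@H](O)C=C | intermediate
8 | 1-({[(3S)-hexa-1,5-dien-3-yl]oxy}methyl)-4-methoxybenzene | C=CC[C@H](OCc1ccc(OC)cc1)C=C | intermediate
9 | 9-{(4S)-4-[(4-methoxybenzyl)oxy]hex-5-en-1-yl}-9-borabicyclo[3.3.1]nonane | C=C[C@@H](OCc1ccc(OC)cc1)CCCB1C2CCCC1CCC2 | intermediate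
10 | (4S)-4-[(4-methoxybenzyl)oxy]hex-5-en-1-ol | OCCC[C@H](OCc1ccc(OC)cc1)C=C | intermediate
11 | methyl methacrylate | C=C(C)C(=O)OC | starting material
12 | methyl (2E,4S)-7-hydroxy-4-[(4-methoxybenzyl)oxy]-2-methylhept-2-enoate | OCCC[C@H](OCc1ccc(OC)cc1)/C=C(\C)C(=O)OC | intermediate
13 | methyl (2E,4S)-4-[(4-methoxybenzyl)oxy]-2-methyl-7-oxohept-2-enoate | O=CCC[C@H](OCc1ccc(OC)cc1)/C=C(\C)C(=O)OC | intermediate
14 | methyl (2E,4S)-8-[(4S,5S)-5-ethynyl-2,2-dimethyl-1,3-dioxolan-4-yl]-7-hydroxy-4-[(4-methoxybenzyl)oxy]-2-methylnona-2,8-dienoate (C4 epimers, clerodane numbering) | C#C[C@@H]1OC(C)(C)O[C@H]1C(=C)C(O)CC[C@H](OCc1ccc(OC)cc1)/C=C(\C)C(=O)OC | intermediate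
15 | methyl 4-hydroxy-1-[(4-methoxybenzyl)oxy]-6,7-(isopropylidenedioxy)-5,9-dimethyl-8-methylidene-trans-decalin-9-carboxylate (C4 epimers; C1, C5, C6, C7, C9, C10 as in the target) | OC1CC[C@H](OCc3ccc(OC)cc3)[C@@H]2[C@]1(C)[C@H](OC4(C)C)[C@@H](O4)C(=C)[C@@]2(C)C(=O)OC | intermediate
16 | 8-hydroperoxy-8-methyl analogue of 17 (C4 epimers) | OC1CC[C@H](OCc3ccc(OC)cc3)[C@@H]2[C@]1(C)[C@H](OC4(C)C)[C@@H](O4)[C@@](C)(OO)[C@@]2(C)C(=O)OC | intermediate
17 | methyl 4,8-dihydroxy-1-[(4-methoxybenzyl)oxy]-6,7-(isopropylidenedioxy)-5,8,9-trimethyl-trans-decalin-9-carboxylate (C4 epimers; other centres as in the target) | OC1CC[C@H](OCc3ccc(OC)cc3)[C@@H]2[C@]1(C)[C@H](OC4(C)C)[C@@H](O4)[C@@](C)(O)[C@@]2(C)C(=O)OC | intermediate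
18 | 9-(hydroxymethyl)-4,8-diol corresponding to 17 (C4 epimers) | OC1CC[C@H](OCc3ccc(OC)cc3)[C@@H]2[C@]1(C)[C@H](OC4(C)C)[C@@H](O4)[C@@](C)(O)[C@@]2(C)CO | intermediate
19 | 8-hydroxy-1-[(4-methoxybenzyl)oxy]-6,7-(isopropylidenedioxy)-5,8,9-trimethyl-4-oxo-trans-decalin-9-carbaldehyde (centres as in the target) | O=C1CC[C@H](OCc3ccc(OC)cc3)[C@@H]2[C@]1(C)[C@H](OC4(C)C)[C@@H](O4)[C@@](C)(O)[C@@]2(C)C=O | intermediate
20 | 2-methylprop-2-en-1-ol | CC(=C)CO | starting material
21 | 2-[(tributylstannyl)methyl]prop-2-en-1-ol | OCC(=C)C[Sn](CCCC)(CCCC)CCCC | intermediate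
22 | 2-[(tributylstannyl)methyl]prop-2-en-1-yl prop-2-enoate | C=CC(=O)OCC(=C)C[Sn](CCCC)(CCCC)CCCC | intermediate
23 | (11R)-homoallylic alcohol from 19 [C11: CH(OH)CH2C(=CH2)CH2OC(O)CH=CH2] | O=C1CC[C@H](OCc3ccc(OC)cc3)[C@@H]2[C@]1(C)[C@H](OC4(C)C)[C@@H](O4)[C@@](C)(O)[C@@]2(C)[C@@H](CC(=C)COC(=O)C=C)O | intermediate
24 | 11-O-isobutyrate of 23 | O=C1CC[C@H](OCc3ccc(OC)cc3)[C@@H]2[C@]1(C)[C@H](OC4(C)C)[C@@H](O4)[C@@](C)(O)[C@@]2(C)[C@@H](CC(=C)COC(=O)C=C)OC(=O)C(C)C | intermediate
25 | 6-hydroxy-7,8-O-isopropylidene isomer of 24 | O=C1CC[C@H](OCc3ccc(OC)cc3)[C@@H]2[C@]1(C)[C@H](O)[C@@H](OC4(C)C)[C@@](C)(O4)[C@@]2(C)[C@@H](CC(=C)COC(=O)C=C)OC(=O)C(C)C | intermediate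
26 | 6-O-acetate of 25 | O=C1CC[C@H](OCc3ccc(OC)cc3)[C@@H]2[C@]1(C)[C@H](OC(C)=O)[C@@H](OC4(C)C)[C@@](C)(O4)[C@@]2(C)[C@@H](CC(=C)COC(=O)C=C)OC(=O)C(C)C | intermediate
27 | 6-O-acetyl-7,8-diol (26 without the acetonide) | O=C1CC[C@H](OCc3ccc(OC)cc3)[C@@H]2[C@]1(C)[C@H](OC(C)=O)[C@@H](O)[C@@](C)(O)[C@@]2(C)[C@@H](CC(=C)COC(=O)C=C)OC(=O)C(C)C | intermediate
28 | 7-O-isobutyrate of 27 | O=C1CC[C@H](OCc3ccc(OC)cc3)[C@@H]2[C@]1(C)[C@H](OC(C)=O)[C@@H](OC(=O)C(C)C)[C@@](C)(O)[C@@]2(C)[C@@H](CC(=C)COC(=O)C=C)OC(=O)C(C)C | intermediate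
29 | 4(18)-methylidene compound from 28 | C=C1CC[C@H](OCc3ccc(OC)cc3)[C@@H]2[C@]1(C)[C@H](OC(C)=O)[C@@H](OC(=O)C(C)C)[C@@](C)(O)[C@@]2(C)[C@@H](CC(=C)COC(=O)C=C)OC(=O)C(C)C | intermediate
30 | 1-O-(4-methoxybenzyl) ether of the target | C=C1CC[C@H](OCc3ccc(OC)cc3)[C@@H]2[C@]1(C)[C@H](OC(C)=O)[C@@H](OC(=O)C(C)C)[C@@](C)(O)[C@@]2(C)[C@@H](CC3=CC(=O)OC3)OC(=O)C(C)C | intermediate
31 | (1S,5S,6S,7R,8S,9R,10R,11R)-6-acetoxy-1,8-dihydroxy-7,11-bis(2-methylpropanoyloxy)cleroda-4(18),13-dien-15,16-olide | C=C1CC[C@H](O)[C@@H]2[C@]1(C)[C@H](OC(C)=O)[C@@H](OC(=O)C(C)C)[C@@](C)(O)[C@@]2(C)[C@@H](CC1=CC(=O)OC1)OC(=O)C(C)C | target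

**Totals**
Total step count: 21 (19 on the main line and fragments, 2 for reagent 22).
Longest linear sequence: 16 steps (steps 4–12 and 15–21).

**Three steps most likely to fail**

Step 10 (radical bicyclisation/hydration). The α-ester C9 radical may be quenched before it closes ring B, and the C9 facial selectivity rests on an A(1,3) argument that is not proven for this system. The fallback closes the rings one at a time and sets out from 14. Fe(acac)3 and PhSiH3 in EtOH at 60 °C give the reductive radical conjugate addition only, forming the monocyclic ring A ester F1. LiN(iPr)2 and Me3SiCl convert it into the silyl ketene acetal F2. Ph3PAuCl/AgBF4 (cat.) in CH2Cl2 then closes ring B by a Conia-ene-type 6-exo-dig carbocyclisation onto the alkyne, and desilylating work-up returns the route to exocyclic alkene 15. This is hydrated separately (Mn(dpm)3, PhSiH3, O2) to 17.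

Step 15 (allylation of the neopentyl, peri-crowded C11 aldehyde). The Lewis-acid-mediated stannane addition may be too slow or too unselective. The fallback sets out from 19 and uses a small organoindium reagent in water. In powder and 3-bromo-2-(bromomethyl)prop-1-ene in THF/H2O give the allylic bromide F3, still under hydroxyl chelation control. CsO2CCH=CH2 in DMF displaces the bromide to give homoallylic alcohol 23, which is isobutyrylated to 24 as before.

Step 7 (cross-metathesis of an allylic-ether alkene with a 1,1-disubstituted acrylate). Conversion may be low. The fallback sets out from 10 and builds the enoate by olefination. OsO4 (cat.), NaIO4 and 2,6-lutidine in dioxane/H2O cleave the vinyl group to the hydroxy aldehyde F4 (present largely as its lactol). Wittig reaction with Ph3P=C(CH3)CO2CH3 in toluene at 80 °C returns the route to 12.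

**Further compounds**
F1 | step 10 | monocyclic ring A ester (methyl 2-cyclohexylpropanoate carrying 1-OPMB, 4-OH, 5-CH3 and the (4S,5S)-5-ethynyl-2,2-dimethyl-1,3-dioxolan-4-yl group at C5; C4 and C9 epimers) | OC1CC[C@H](OCc2ccc(OC)cc2)[C@@H](C(C)C(=O)OC)[C@]1(C)[C@@H]3OC(C)(C)O[C@H]3C#C
F2 | step 10 | silyl ketene acetal (O-trimethylsilyl ketene acetal and 4-O-trimethylsilyl ether of F1) | C[Si](C)(C)OC1CC[C@H](OCc2ccc(OC)cc2)[C@@H](C(C)=C(OC)O[Si](C)(C)C)[C@]1(C)[C@@H]3OC(C)(C)O[C@H]3C#C
F3 | step 15 | allylic bromide [19 with C11 as (R)-CH(OH)CH2C(=CH2)CH2Br] | O=C1CC[C@H](OCc3ccc(OC)cc3)[C@@H]2[C@]1(C)[C@H](OC4(C)C)[C@@H](O4)[C@@](C)(O)[C@@]2(C)[C@@H](CC(=C)CBr)O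
F4 | step 7 | hydroxy aldehyde, (2S)-5-hydroxy-2-[(4-methoxybenzyl)oxy]pentanal | OCCC[C@H](OCc1ccc(OC)cc1)C=O
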